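**Assumption:** atoms are labelled with germacrane numbering (lactone O on C6, ring fusion C7, ester O on C8, oxirane C1–C10, CH2OH = C14, free OH on C3, methyl C15 on C4, exocyclic C11=C13, lactone carbonyl C12); the kinetic resolution is counted as one step.

## Retrosynthetic overview

1. Target 32 ⇐ PMB ether 31 ⇐ open-chain 30: the ten-membered ring is closed last by ring-closing metathesis, forming the (Z)-C4=C5 bond between a styryl group on C6 and an isopropenyl group on C3.
2. 30 ⇐ 29 ⇐ 28 ⇐ 26: the C1–C10 oxirane comes from Sharpless epoxidation of the C14 allylic alcohol; the C8 ester comes from Mitsunobu inversion of the coupling carbinol.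
3. 26 ⇐ aldehyde 24 (fragment A: C1–C4, C8–C10, C14, C15) + bromobutenolide 10 (fragment B: C5–C7, C11–C13): a zinc Barbier coupling forms C7–C8 and unveils the α-methylene lactone.
4. 24 ⇐ dienol 13 + acid 17 through an ester-tethered metathesis to a dihydropyranone, whose reductive opening fixes the C1=C10 geometry; 10 ⇐ resolved dienol 6 + acid 3 through metathesis to the butenolide.
5. Ring order: butenolide (fragment B) and temporary dihydropyranone (fragment A) → α-methylene-γ-lactone at the coupling → oxirane → ten-membered carbocycle.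

## Route

### Fragment B (bromobutenolide 10)

**Step 1**
Reactants: 1 ethyl 2-(hydroxymethyl)acrylate
Product: 2 ethyl 2-{[(tert-butyldimethylsilyl)oxy]methyl}acrylate
Conditions: TBSCl, imidazole, CH2Cl2, 0 °C to rt
Reagents that add atoms: tert-butyldimethylsilyl chloride, CC(C)(C)[Si](C)(C)Cl
Why: Silylation of a primary allylic alcohol with a silyl chloride and imidazole is routine and masks the future C13 oxygen.

**Step 2**
Reactants: 2 ethyl 2-{[(tert-butyldimethylsilyl)oxy]methyl}acrylate
Product: 3 2-{[(tert-butyldimethylsilyl)oxy]methyl}acrylic acid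
Conditions: LiOH·H2O, THF/H2O, 0 °C to rt; then 1 M HCl to pH 4
Reagents that add atoms: lithium hydroxide, [Li+].[OH-]
Why: Saponification of the ethyl ester is faster than attack on the primary silyl ether, and the acrylate carboxylate is a poor Michael acceptor.

**Step 3**
Reactants: 4 (E)-cinnamaldehyde
Product: 5 racemic (E)-1-phenylpenta-1,4-dien-3-ol
Conditions: CH2=CHMgBr, THF, −78 to 0 °C; aq NH4Cl
Reagents that add atoms: vinylmagnesium bromide, C=C[Mg]Br
Why: Grignard 1,2-addition to the enal gives the bis-allylic carbinol that will become C6.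

**Step 4**
Reactants: 5 racemic (E)-1-phenylpenta-1,4-dien-3-ol
Product: 6 (S,E)-1-phenylpenta-1,4-dien-3-ol
Conditions: immobilised Candida antarctica lipase B, vinyl acetate, hexane, 30 °C, to about 55% conversion
Reagents that add atoms: none
Why: Lipase kinetic resolution (transesterification) acylates the R alcohol (large styryl, medium vinyl, Kazlauskas rule), so the S alcohol needed for C6 is recovered in high ee.

**Step 5**
Reactants: 6 (S,E)-1-phenylpenta-1,4-dien-3-ol; 3 2-{[(tert-butyldimethylsilyl)oxy]methyl}acrylic acid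
Product: 7 (S,E)-1-phenylpenta-1,4-dien-3-yl 2-{[(tert-butyldimethylsilyl)oxy]methyl}acrylate
Conditions: DCC, 4-(dimethylamino)pyridine (cat.), CH2Cl2, 0 °C to rt
Reagents that add atoms: none
Why: Steglich esterification forms the acyl–O bond without touching the carbinol stereocentre.

**Step 6**
Reactants: 7 (S,E)-1-phenylpenta-1,4-dien-3-yl 2-{[(tert-butyldimethylsilyl)oxy]methyl}acrylate
Product: 8 (R)-3-{[(tert-butyldimethylsilyl)oxy]methyl}-5-[(E)-2-phenylethenyl]furan-2(5H)-one
Conditions: second-generation Grubbs catalyst RuCl2(=CHPh)(PCy3)(H2IMes) (5 mol%), CH2Cl2 (0.01 M), 40 °C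
Reagents that add atoms: none
Why: Ring-closing metathesis starts at the terminal vinyl group and closes the five-membered ring onto the acrylate alkene, leaving the slower styryl alkene as the C5 handle (the descriptor changes to R only through CIP priorities).

**Step 7**
Reactants: 8 (R)-3-{[(tert-butyldimethylsilyl)oxy]methyl}-5-[(E)-2-phenylethenyl]furan-2(5H)-one
Product: 9 (R)-3-(hydroxymethyl)-5-[(E)-2-phenylethenyl]furan-2(5H)-one
Conditions: HF·pyridine, THF, 0 °C to rt
Reagents that add atoms: none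
Why: Acidic fluoride desilylation avoids base, which would deprotonate the doubly activated C6–H of the butenolide.

**Step 8**
Reactants: 9 (R)-3-(hydroxymethyl)-5-[(E)-2-phenylethenyl]furan-2(5H)-one
Product: 10 (R)-3-(bromomethyl)-5-[(E)-2-phenylethenyl]furan-2(5H)-one
Conditions: CBr4, PPh3, CH2Cl2, 0 °C
Reagents that add atoms: carbon tetrabromide, BrC(Br)(Br)Br
Why: The Appel reaction converts the primary allylic alcohol into the bromide under neutral conditions by SN2 displacement of the alkoxyphosphonium.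

### Fragment A (aldehyde 24)

**Step 9**
Reactants: 11 methacrolein
Product: 13 (S)-2-methylhexa-1,5-dien-3-ol, via diisopinocampheylborinate ester 12 (not isolated)
Conditions: (−)-Ipc2BOMe, CH2=CHCH2MgBr, Et2O, 0 °C to rt; then 11, −78 °C; then NaOH, H2O2, rt
Reagents that add atoms: allylmagnesium bromide, C=CC[Mg]Br (delivered as (−)-B-allyldiisopinocampheylborane, C=CCB([C@@H]1C[C@@H]2C[C@H]([C@H]1C)C2(C)C)[C@@H]1C[C@@H]2C[C@H]([C@H]1C)C2(C)C)
Why: Brown asymmetric allylboration proceeds through a chair transition state in which the (+)-α-pinene-derived reagent attacks the si face of the aldehyde, setting C3 as S.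

**Step 10**
Reactants: 14 α-methylene-γ-butyrolactone
Product: 17 4-[(tert-butyldimethylsilyl)oxy]-2-methylidenebutanoic acid, via sodium 4-hydroxy-2-methylidenebutanoate 15 (not isolated), via bis-silylated ester 16 (not isolated)
Conditions: NaOH (1.0 equiv), H2O/THF, rt; evaporate; TBSCl (2.2 equiv), imidazole, DMF, rt; then K2CO3, MeOH/H2O, 0 °C; 1 M HCl to pH 4–5
Reagents that add atoms: sodium hydroxide, [Na+].[OH-]; tert-butyldimethylsilyl chloride, CC(C)(C)[Si](C)(C)Cl
Why: Saponification opens the lactone, double silylation caps both oxygens, and the far more labile silyl ester is then hydrolysed selectively.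

**Step 11**
Reactants: 13 (S)-2-methylhexa-1,5-dien-3-ol; 17 4-[(tert-butyldimethylsilyl)oxy]-2-methylidenebutanoic acid
Product: 18 (S)-2-methylhexa-1,5-dien-3-yl 4-[(tert-butyldimethylsilyl)oxy]-2-methylidenebutanoate
Conditions: DCC, 4-(dimethylamino)pyridine (cat.), CH2Cl2, 0 °C to rt
Reagents that add atoms: none
Why: Steglich esterification tethers C14 (the carboxyl carbon) to O3 so that the next ring closure can dictate the alkene geometry.

**Step 12**
Reactants: 18 (S)-2-methylhexa-1,5-dien-3-yl 4-[(tert-butyldimethylsilyl)oxy]-2-methylidenebutanoate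
Product: 19 (S)-3-{2-[(tert-butyldimethylsilyl)oxy]ethyl}-6-(prop-1-en-2-yl)-5,6-dihydro-2H-pyran-2-one
Conditions: second-generation Grubbs catalyst RuCl2(=CHPh)(PCy3)(H2IMes) (5 mol%), CH2Cl2 (5 mM), 40 °C
Reagents that add atoms: none
Why: Ring-closing metathesis between the allyl terminus and the acrylate alkene gives the six-membered unsaturated lactone, in which C14 and C2 are forced cis across C10=C1; the isopropenyl group cannot close a viable ring.

**Step 13**
Reactants: 19 (S)-3-{2-[(tert-butyldimethylsilyl)oxy]ethyl}-6-(prop-1-en-2-yl)-5,6-dihydro-2H-pyran-2-one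
Product: 20 (2Z,5S)-2-{2-[(tert-butyldimethylsilyl)oxy]ethyl}-6-methylhepta-2,6-diene-1,5-diol
Conditions: iBu2AlH (4 equiv), CH2Cl2, −78 to 0 °C; aq Rochelle salt
Reagents that add atoms: none
Why: Hydride 1,2-reduction of the unsaturated lactone to the diol preserves the ring-imposed geometry, giving the trisubstituted alkene with CH2OH cis to C2.

**Step 14**
Reactants: 20 (2Z,5S)-2-{2-[(tert-butyldimethylsilyl)oxy]ethyl}-6-methylhepta-2,6-diene-1,5-diol
Product: 21 (3S,5Z)-8-[(tert-butyldimethylsilyl)oxy]-6-{[(tert-butyldiphenylsilyl)oxy]methyl}-2-methylocta-1,5-dien-3-ol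
Conditions: TBDPSCl (1.05 equiv), imidazole, CH2Cl2, −20 to 0 °C
Reagents that add atoms: tert-butyldiphenylsilyl chloride, CC(C)(C)[Si](Cl)(c1ccccc1)c1ccccc1
Why: The bulky silyl chloride selectively protects the primary allylic C14 hydroxyl over the secondary C3 hydroxyl.

**Step 15**
Reactants: 21 (3S,5Z)-8-[(tert-butyldimethylsilyl)oxy]-6-{[(tert-butyldiphenylsilyl)oxy]methyl}-2-methylocta-1,5-dien-3-ol
Product: 22 4-methoxybenzyl ether of 21 at O3
Conditions: NaH, 4-methoxybenzyl chloride, Bu4NI (cat.), THF/DMF, 0 °C to rt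
Reagents that add atoms: 4-methoxybenzyl chloride, COc1ccc(CCl)cc1
Why: Williamson etherification protects O3 with a group that can later be removed oxidatively under neutral conditions; the C–O3 bond at the stereocentre is not broken.

**Step 16**
Reactants: 22 4-methoxybenzyl ether of 21 at O3
Product: 23 (3Z,6S)-3-{[(tert-butyldiphenylsilyl)oxy]methyl}-6-[(4-methoxybenzyl)oxy]-7-methylocta-3,7-dien-1-ol
Conditions: pyridinium p-toluenesulfonate (0.2 equiv), MeOH, rt
Reagents that add atoms: none
Why: Mild acid methanolysis removes the primary TBS ether while the TBDPS and PMB ethers survive.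

**Step 17**
Reactants: 23 (3Z,6S)-3-{[(tert-butyldiphenylsilyl)oxy]methyl}-6-[(4-methoxybenzyl)oxy]-7-methylocta-3,7-dien-1-ol
Product: 24 (3Z,6S)-3-{[(tert-butyldiphenylsilyl)oxy]methyl}-6-[(4-methoxybenzyl)oxy]-7-methylocta-3,7-dienal
Conditions: Dess–Martin periodinane, pyridine, CH2Cl2, 0 °C; used at once
Reagents that add atoms: none
Why: Buffered Dess–Martin oxidation gives the β,γ-unsaturated aldehyde (C8) without isomerising the alkene into conjugation.

### Coupling and endgame

**Step 18**
Reactants: 24 (3Z,6S)-3-{[(tert-butyldiphenylsilyl)oxy]methyl}-6-[(4-methoxybenzyl)oxy]-7-methylocta-3,7-dienal; 10 (R)-3-(bromomethyl)-5-[(E)-2-phenylethenyl]furan-2(5H)-one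
Product: 26 (4R,5R)-4-[(1S,3Z,6S)-3-{[(tert-butyldiphenylsilyl)oxy]methyl}-1-hydroxy-6-[(4-methoxybenzyl)oxy]-7-methylocta-3,7-dien-1-yl]-3-methylidene-5-[(E)-2-phenylethenyl]oxolan-2-one, via allylzinc bromide 25 (not isolated)
Conditions: Zn dust (3 equiv), THF/sat. aq NH4Cl (3:1), 0 °C to rt
Reagents that add atoms: none
Why: In this Barbier allylation the allylzinc adds through C7 in a six-membered chair transition state, anti to the styryl group (6,7-trans, C7 = R) and with the aldehyde chain equatorial, which gives the anti carbinol (C8 = S, the epimer of the target) and the exocyclic methylene.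

**Step 19**
Reactants: 26 the (8S)-alcohol from step 18; 27 (S)-2-methylbutanoic acid
Product: 28 (1R,3Z,6S)-3-{[(tert-butyldiphenylsilyl)oxy]methyl}-6-[(4-methoxybenzyl)oxy]-7-methyl-1-[(2R,3R)-4-methylidene-5-oxo-2-((E)-2-phenylethenyl)oxolan-3-yl]octa-3,7-dien-1-yl (2S)-2-methylbutanoate
Conditions: PPh3, diisopropyl azodicarboxylate, toluene, 0 °C to rt
Reagents that add atoms: none
Why: Mitsunobu esterification displaces the activated C8 oxygen by SN2 with the carboxylate, inverting C8 from S to R and installing the ester in one operation; the acid stereocentre is not enolised.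

**Step 20**
Reactants: 28 the (8R)-ester TBDPS ether
Product: 29 (1R,3Z,6S)-3-(hydroxymethyl)-6-[(4-methoxybenzyl)oxy]-7-methyl-1-[(2R,3R)-4-methylidene-5-oxo-2-((E)-2-phenylethenyl)oxolan-3-yl]octa-3,7-dien-1-yl (2S)-2-methylbutanoate
Conditions: HF·pyridine, pyridine, THF, 0 °C to rt
Reagents that add atoms: none
Why: Buffered fluoride cleaves the primary allylic silyl ether without touching the esters, the α-methylene lactone or the PMB ether.

**Step 21**
Reactants: 29 the C14 allylic alcohol
Product: 30 (1R)-2-[(2S,3R)-2-(hydroxymethyl)-3-{(2S)-2-[(4-methoxybenzyl)oxy]-3-methylbut-3-en-1-yl}oxiran-2-yl]-1-[(2R,3R)-4-methylidene-5-oxo-2-((E)-2-phenylethenyl)oxolan-3-yl]ethyl (2S)-2-methylbutanoate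
Conditions: Ti(OiPr)4 (0.3 equiv), L-(+)-diethyl tartrate (0.36 equiv), t-BuOOH, 4 Å molecular sieves, CH2Cl2, −20 °C
Reagents that add atoms: tert-butyl hydroperoxide, CC(C)(C)OO
Why: Sharpless asymmetric epoxidation touches only the free allylic alcohol, and the L-(+)-tartrate delivers oxygen to the face that gives C1 = R and C10 = S by reagent control.

**Step 22**
Reactants: 30 the open-chain epoxy alcohol
Product: 31 3-O-(4-methoxybenzyl) ether of the target (ten-membered ring closed, C4=C5 Z)
Conditions: second-generation Grubbs catalyst RuCl2(=CHPh)(PCy3)(H2IMes) (15 mol%, in portions), toluene (1 mM), 80 °C, argon sparge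
Reagents that add atoms: none
Why: Ring-closing metathesis expels styrene and joins C5 to the isopropenyl carbon C4; the trans-oxirane and the lactone pre-organise the chain, and the strain of a ten-membered ring makes the Z trisubstituted alkene the accessible isomer.

**Step 23**
Reactants: 31 3-O-(4-methoxybenzyl) ether of the target
Product: 32 target (CNP0356520.3)
Conditions: DDQ, CH2Cl2/pH 7 phosphate buffer, 0 °C to rt
Reagents that add atoms: none
Why: Oxidative PMB cleavage under buffered neutral conditions frees the C3 hydroxyl without opening the oxirane or adding to the α-methylene lactone.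

## Compound list

1 | ethyl 2-(hydroxymethyl)acrylate | C=C(CO)C(=O)OCC | starting material
2 | ethyl 2-{[(tert-butyldimethylsilyl)oxy]methyl}acrylate | C=C(CO[Si](C)(C)C(C)(C)C)C(=O)OCC | intermediate
3 | 2-{[(tert-butyldimethylsilyl)oxy]methyl}acrylic acid | C=C(CO[Si](C)(C)C(C)(C)C)C(=O)O | intermediate
4 | (E)-cinnamaldehyde | O=C/C=C/c1ccccc1 | starting material
5 | racemic (E)-1-phenylpenta-1,4-dien-3-ol | C=CC(O)/C=C/c1ccccc1 | intermediate
6 | (S,E)-1-phenylpenta-1,4-dien-3-ol | C=C[C@H](O)/C=C/c1ccccc1 | intermediate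
7 | (S,E)-1-phenylpenta-1,4-dien-3-yl 2-{[(tert-butyldimethylsilyl)oxy]methyl}acrylate | C=C[C@H](OC(=O)C(=C)CO[Si](C)(C)C(C)(C)C)/C=C/c1ccccc1 | intermediate
8 | (R)-3-{[(tert-butyldimethylsilyl)oxy]methyl}-5-[(E)-2-phenylethenyl]furan-2(5H)-one | O=C1O[C@H](/C=C/c2ccccc2)C=C1CO[Si](C)(C)C(C)(C)C | intermediate
9 | (R)-3-(hydroxymethyl)-5-[(E)-2-phenylethenyl]furan-2(5H)-one | O=C1O[C@H](/C=C/c2ccccc2)C=C1CO | intermediate
10 | (R)-3-(bromomethyl)-5-[(E)-2-phenylethenyl]furan-2(5H)-one (fragment B) | O=C1O[C@H](/C=C/c2ccccc2)C=C1CBr | intermediate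
11 | methacrolein | C=C(C)C=O | starting material
12 | (S)-2-methylhexa-1,5-dien-3-yl diisopinocampheylborinate (not isolated) | C=CC[C@H](OB([C@@H]1C[C@@H]2C[C@H]([C@H]1C)C2(C)C)[C@@H]1C[C@@H]2C[C@H]([C@H]1C)C2(C)C)C(C)=C | intermediate
13 | (S)-2-methylhexa-1,5-dien-3-ol | C=CC[C@H](O)C(C)=C | intermediate
14 | α-methylene-γ-butyrolactone | C=C1CCOC1=O | starting material
15 | sodium 4-hydroxy-2-methylidenebutanoate (not isolated) | C=C(CCO)C(=O)[O-].[Na+] | intermediate
16 | tert-butyldimethylsilyl 4-[(tert-butyldimethylsilyl)oxy]-2-methylidenebutanoate (not isolated) | C=C(CCO[Si](C)(C)C(C)(C)C)C(=O)O[Si](C)(C)C(C)(C)C | intermediate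
17 | 4-[(tert-butyldimethylsilyl)oxy]-2-methylidenebutanoic acid | C=C(CCO[Si](C)(C)C(C)(C)C)C(=O)O | intermediate
18 | (S)-2-methylhexa-1,5-dien-3-yl 4-[(tert-butyldimethylsilyl)oxy]-2-methylidenebutanoate | C=CC[C@H](OC(=O)C(=C)CCO[Si](C)(C)C(C)(C)C)C(C)=C | intermediate
19 | (S)-3-{2-[(tert-butyldimethylsilyl)oxy]ethyl}-6-(prop-1-en-2-yl)-5,6-dihydro-2H-pyran-2-one | O=C1O[C@H](C(C)=C)CC=C1CCO[Si](C)(C)C(C)(C)C | intermediate
20 | (2Z,5S)-2-{2-[(tert-butyldimethylsilyl)oxy]ethyl}-6-methylhepta-2,6-diene-1,5-diol | OC/C(CCO[Si](C)(C)C(C)(C)C)=C\C[C@H](O)C(C)=C | intermediate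
21 | (3S,5Z)-8-[(tert-butyldimethylsilyl)oxy]-6-{[(tert-butyldiphenylsilyl)oxy]methyl}-2-methylocta-1,5-dien-3-ol | CC(C)(C)[Si](OC/C(CCO[Si](C)(C)C(C)(C)C)=C\C[C@H](O)C(C)=C)(c1ccccc1)c1ccccc1 | intermediate
22 | 4-methoxybenzyl ether of 21 at O3 | CC(C)(C)[Si](OC/C(CCO[Si](C)(C)C(C)(C)C)=C\C[C@H](OCc1ccc(OC)cc1)C(C)=C)(c1ccccc1)c1ccccc1 | intermediate
23 | (3Z,6S)-3-{[(tert-butyldiphenylsilyl)oxy]methyl}-6-[(4-methoxybenzyl)oxy]-7-methylocta-3,7-dien-1-ol | CC(C)(C)[Si](OC/C(CCO)=C\C[C@H](OCc1ccc(OC)cc1)C(C)=C)(c1ccccc1)c1ccccc1 | intermediate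
24 | (3Z,6S)-3-{[(tert-butyldiphenylsilyl)oxy]methyl}-6-[(4-methoxybenzyl)oxy]-7-methylocta-3,7-dienal (fragment A) | CC(C)(C)[Si](OC/C(CC=O)=C\C[C@H](OCc1ccc(OC)cc1)C(C)=C)(c1ccccc1)c1ccccc1 | intermediate
25 | allylzinc bromide from 10 (not isolated) | O=C1O[C@H](/C=C/c2ccccc2)C=C1C[Zn]Br | intermediate
26 | Barbier adduct, (8S)-alcohol: 6,12-olide with exocyclic methylene, C6 styryl, C14 OTBDPS, O3 PMB | C=C1C(=O)O[C@H](/C=C/c2ccccc2)[C@H]1[C@@H](O)C/C(CO[Si](c2ccccc2)(c2ccccc2)C(C)(C)C)=C/C[C@H](OCc2ccc(OC)cc2)C(C)=C | intermediate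
27 | (S)-2-methylbutanoic acid | CC[C@H](C)C(=O)O | starting material
28 | (8R)-(2S)-2-methylbutanoate of the C8-inverted alcohol, C14 OTBDPS, O3 PMB | C=C1C(=O)O[C@H](/C=C/c2ccccc2)[C@H]1[C@H](OC(=O)[C@@H](C)CC)C/C(CO[Si](c2ccccc2)(c2ccccc2)C(C)(C)C)=C/C[C@H](OCc2ccc(OC)cc2)C(C)=C | intermediate
29 | C14 allylic alcohol (desilylated 28) | C=C1C(=O)O[C@H](/C=C/c2ccccc2)[C@H]1[C@H](OC(=O)[C@@H](C)CC)C/C(CO)=C/C[C@H](OCc2ccc(OC)cc2)C(C)=C | intermediate
30 | (1R,10S)-epoxy alcohol, open chain | C=C1C(=O)O[C@H](/C=C/c2ccccc2)[C@H]1[C@H](OC(=O)[C@@H](C)CC)C[C@@]2(CO)O[C@@H]2C[C@H](OCc3ccc(OC)cc3)C(C)=C | intermediate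
31 | 3-O-(4-methoxybenzyl) ether of the target | C=C1C(=O)O[C@@H]2/C=C(/C)[C@@H](OCc4ccc(OC)cc4)C[C@H]3O[C@]3(CO)C[C@@H](OC(=O)[C@@H](C)CC)[C@@H]12 | intermediate
32 | (1R,3S,6R,7R,8R,10S,4Z)-1,10-epoxy-3,14-dihydroxy-8-[(2S)-2-methylbutanoyloxy]germacra-4,11(13)-dien-12,6-olide | C=C1C(=O)O[C@@H]2/C=C(/C)[C@@H](O)C[C@H]3O[C@]3(CO)C[C@@H](OC(=O)[C@@H](C)CC)[C@@H]12 | target

## Step count and risks

Total steps: 23. Longest linear sequence: 14 (step 9 or step 10, then steps 11–23), which is 0.61 of the total.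

**Step 19 (Mitsunobu inversion at the hindered C8 carbinol).** Elimination towards C7 or C9, or simply no reaction, is possible because C8 sits between the lactone ring and a branched allylic carbon. The fallback sets out from alcohol 26. It is converted with Tf2O and pyridine in CH2Cl2 at −78 °C into the C8 trifluoromethanesulfonate F1. F1 is displaced with caesium (S)-2-methylbutanoate (made from 27 and Cs2CO3) and 18-crown-6 in toluene at 0 °C to rt. This is an SN2 reaction of a naked carboxylate on an isolated sulfonate, not a redox condensation, and it also inverts C8. The fallback rejoins the route at ester 28.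

**Step 21 (Sharpless epoxidation of a cis-substituted trisubstituted allylic alcohol in a polyfunctional chain).** Such substrates react slowly and the existing stereocentres may oppose the tartrate. The fallback sets out from allylic alcohol 29 and reverses the order of events. Ring-closing metathesis with RuCl2(=CHPh)(PCy3)(H2IMes) in dilute toluene at 80 °C first gives the ten-membered dienol F2, in which C2 and C9 are trans across C1=C10 and C4=C5 is Z. Hydroxyl-directed epoxidation with VO(acac)2 and t-BuOOH in CH2Cl2 at 0 °C then uses the rigid ring: only the outer face of the C1=C10 alkene is open, and the C14 hydroxyl delivers the oxidant there. The fallback rejoins the route at 31.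

**Step 22 (ring-closing metathesis to a ten-membered ring with a trisubstituted alkene).** Loading onto the internal styryl alkene and attack on the hindered isopropenyl group next to the bulky PMB ether may be too slow, giving oligomers instead. The fallback sets out from 30. The PMB group is removed first (DDQ, CH2Cl2/pH 7 buffer) to give the epoxy diol F3. Its free allylic C3 hydroxyl is smaller and can assist the ruthenium alkylidene. Ring closure with the second-generation Hoveyda–Grubbs catalyst RuCl2(=CH-C6H4-2-OiPr)(H2IMes) in toluene at 80 °C under high dilution then leads directly to the target, so the fallback rejoins the route at 32.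

## Further compounds

F1 | step 19 | C8 trifluoromethanesulfonate of alcohol 26 | C=C1C(=O)O[C@H](/C=C/c2ccccc2)[C@H]1[C@@H](OS(=O)(=O)C(F)(F)F)C/C(CO[Si](c2ccccc2)(c2ccccc2)C(C)(C)C)=C/C[C@H](OCc2ccc(OC)cc2)C(C)=C
F2 | step 21 | ten-membered 1(10),4-dienol: 3-O-PMB, 14-OH, 8-ester, no oxirane | C=C1C(=O)O[C@@H]2/C=C(/C)[C@@H](OCc3ccc(OC)cc3)C/C=C(\CO)C[C@@H](OC(=O)[C@@H](C)CC)[C@@H]12
F3 | step 22 | open-chain epoxy diol (30 without the PMB group) | C=C1C(=O)O[C@H](/C=C/c2ccccc2)[C@H]1[C@H](OC(=O)[C@@H](C)CC)C[C@@]2(CO)O[C@@H]2C[C@H](O)C(C)=C
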